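## The problem

Numbering used throughout (drimane type): ring A = C1–C2–C3–C4–C5–C10, ring B = C5–C6–C7–C8–C9–C10. C4 carries the gem-dimethyl group, C8 a methyl and H, C9 a methyl and the benzylic carbon C11, which bears the quinone. Target **15** is (8S,9R); in the SMILES, C9 is the `[C@@]2(C)` atom and C8 the `[C@@H]2C` atom.

- The ring-fusion double bond C5=C10 is tetrasubstituted and wedged between two quaternary carbons (C4 and C9). It must sit there and not at C5–C6 or C1–C10, and neither an olefination nor a late alkylation can place it.
- The only stereocentres, quaternary C9 and tertiary C8, are adjacent. Their methyl groups are cis, so C11 is trans to the C8 methyl. Nothing else in the molecule can steer them, so C8 must be set absolutely and C9 from C8.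
- C9–C11 is a neopentyl bond to a 2,6-dioxygenated benzyl group. Made late on a finished decalin, it costs a hindered carbonyl addition and a deoxygenation.
- The 2-hydroxy-5-methoxyquinone is a vinylogous acid/ester that will not survive organometallics, strong acid or reductants. It must be unveiled last from an inert arene, with OH on the carbon next to the alkylated one.
- The enabling feature is that C10 is sp2. Read as a former carbonyl carbon, C10–C9–C8 is the C1–C2–C3 triad of 2-methylcyclohex-2-enone. The trans relation of the C8 methyl and C11 is what conjugate addition at C8 followed by anti alkylation of the enolate at C9 delivers.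
- The same C10 carbonyl, with C5 as its only hydrogen-bearing α-carbon and the gem-dimethyl C4 attached to C5, is the footprint of a 4-methylpent-3-enyl chain closing by a cation–olefin reaction that ends at C5=C10.

## Retrosynthesis

**15 ⇒ 14 ⇒ 13 (no C–C bond cut).** The hydroxy-methoxyquinone is traced to the 2,5-dimethoxyquinone **14** and then to the 2,3,5,6-tetramethoxyphenyl compound **13**. This arene tolerates organometallics and acid, and its single free position is para to C11, so it cannot trap a cation in the terpenoid part. The forward reactions must give para-quinone oxidation without touching C5=C10, then hydrolysis of only the methoxy group flanked by C11.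

**13 ⇒ 11 ⇒ 8 + 9 (cut C4–C5 and C1–C10; C5=C10 returns to C10=O).** This removes ring A, the gem-dimethyl carbon and the hindered alkene in one stroke. It leaves the monocyclic ketone **8** and the commercial bromide **9**.
- The neighbouring cut C9–C11 on the bicycle would leave a neopentyl aldehyde to be arylated and deoxygenated.
- A cycloaddition cut of ring B (C9–C10 / C7–C8) would put the alkene at C5–C6 and create a C10 stereocentre only to erase it.
- The forward reaction needs 1,2-addition of the C6 chain to a hindered ketone (carbinol **11**, both epimers usable), then acid. Ionisation and loss of H5 give diene **12**; the chain cation at C4 is captured by C5; the resulting C10 cation loses H5.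
- That C10 cation is the one on which the biosynthetic 1,2-shift cascade ends. Here it is reached by ring closure, so C8 and C9 are already in place and no group has to migrate.

**8 ⇒ 5 + Me3Al + 4 (cut C8–CH3 and C9–C11).** The 19-carbon ketone **8**, with both stereocentres and the arene, falls apart into the achiral enone **5**, a methyl nucleophile and the benzylic bromide **4**.
- Cutting C9–CH3 instead (methylating a 2-benzyl enolate) would put the methyl anti to the C8 methyl, the wrong diastereomer.
- Cutting only C9–C11 from a preformed 2,3-dimethylcyclohexanone would need a separate source of C8 and regiocontrol of enolisation.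
- The forward reaction needs catalyst-controlled methyl transfer to C8, then alkylation of the regiodefined enolate at C9 anti to the new methyl.

**4 ⇒ 3 ⇒ 1 (cut C11–aryl).** The bromide **4** comes from the alcohol **3**, made by hydroxymethylation of 1,2,4,5-tetramethoxybenzene **1**. Each free position of **1** lies between two methoxy groups, so lithiation is unambiguous.

## Roads not taken

**Alternative 1: biomimetic rearrangement of a preformed drimane (the most obvious route).** No ring bond is cut. (+)-Sclareolide **A1** is degraded to a C9 aldehyde, arylated and deoxygenated to the 8(12)-drimenyl arene **A2**. Acid then drives the C9→C8 hydride shift and the C10→C9 methyl shift to **13**.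
- The chosen plan is better because **A2** already costs a degradation, a hindered aryl addition and a neopentyl benzylic deoxygenation.
- In this route C8 and C9 are created inside a cation cascade. Its partitioning (proton loss at the C8 or C9 cation, further H5/C4-methyl shifts, capture by an aryl oxygen) is under no external control.
- The chosen route sets both centres before any cation exists and enters the same terminal C10 cation directly.

**Alternative 2: Diels–Alder construction of ring B.** The cut is C9–C10 and C7–C8. 6,6-Dimethyl-1-vinylcyclohexene **A3** and (E)-2-methylbut-2-enal **A4** would give the Δ5(6) aldehyde **A5**. Aryl addition, deoxygenation and acid isomerisation of the alkene into C5=C10 would follow.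
- The two alkyl groups of **A3** direct regiochemistry in opposite senses.
- Enantiocontrol with an α,β-disubstituted enal and a hindered diene is demanding.
- A C10 stereocentre is made only to be destroyed, the alkene lands in the wrong place, and the neopentyl deoxygenation remains. The chosen plan avoids all four and is shorter.

**Alternative 3: dearomatisation by Birch reduction–alkylation.** The cut is C9–CH3 on a flat precursor. The chiral tetralin amide **A6** (the enantiomer meant to give 9R) would be reduced and methylated to the 1,4-diene **A7**. C5=C10 survives as the unreduced ring-fusion alkene and C9 becomes quaternary. A hydroxyl-directed hydrogenation of C7=C8 and aryl addition/deoxygenation would follow.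
- The ring-B pattern fits a Birch product well, but facial control by the amide enolate needs one ortho substituent to fix the enolate geometry.
- In **A6** both ortho positions carry alkyl groups of nearly equal size (the C8 methyl and C1H2), so C9 would not be controlled.
- One of two alkenes must then be hydrogenated selectively, and the deoxygenation returns.

Key step: step 3

Assumption: the sense of induction of the Cu/phosphoramidite catalyst in step 3 is taken to parallel its behaviour with cyclohex-2-enone. If the opposite sense is found, the antipodal ligand is used.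

## Route

Step 1
Reactants: 1 1,2,4,5-tetramethoxybenzene
Product: 3 (2,3,5,6-tetramethoxyphenyl)methanol, via 2,3,5,6-tetramethoxyphenyllithium 2 (not isolated)
Conditions: n-BuLi, TMEDA, THF, 0 °C → rt; (CH2O)n, 0 °C → rt; H2O
Reagents that add atoms: paraformaldehyde (formaldehyde unit), C=O
Why: Directed ortho-lithiation; both free positions of 1 are equivalent and doubly activated by flanking methoxy groups. The aryllithium is hydroxymethylated by formaldehyde released from paraformaldehyde.

Step 2
Reactants: 3 (2,3,5,6-tetramethoxyphenyl)methanol
Product: 4 3-(bromomethyl)-1,2,4,5-tetramethoxybenzene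
Conditions: PBr3 (0.4 equiv), Et2O, 0 °C; used without storage
Reagents that add atoms: phosphorus tribromide, BrP(Br)Br
Why: Standard conversion of an electron-rich benzylic alcohol to the bromide. Low temperature and short contact limit self-alkylation at the one free, hindered ring position.

Step 3
Reactants: 5 2-methylcyclohex-2-en-1-one; 4 3-(bromomethyl)-1,2,4,5-tetramethoxybenzene
Product: 8 (2R,3S)-2,3-dimethyl-2-[(2,3,5,6-tetramethoxyphenyl)methyl]cyclohexan-1-one, via dimethylaluminium enolate 6 (not isolated), via lithium trimethylalanate enolate 7 (not isolated)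
Conditions: Me3Al (1.3 equiv), CuTC (2 mol %), (S)-BINOL/bis[(R)-1-phenylethyl]amine phosphoramidite (4 mol %), Et2O, −30 °C; MeLi (1.3 equiv), THF/DMPU, −30 °C; 4 (1.2 equiv), −30 °C → rt; H2O
Reagents that add atoms: trimethylaluminium, C[Al](C)C
Why: Cu(I)/phosphoramidite-catalysed conjugate transfer of methyl from Me3Al to C3 of enone 5 (π-complex, Cu(III) σ-enolate, reductive elimination) sets C8 under catalyst control and leaves the regiodefined tetrasubstituted aluminium enolate 6; MeLi converts 6 into the more nucleophilic alanate 7, which is C-benzylated by 4. The closest known reaction type is asymmetric conjugate addition to α-substituted cyclohexenones with trapping of the metal enolate by allylic or benzylic halides. No ring is closed. C9 is set by substrate control: in the half-chair enolate the new C3 methyl sits pseudoaxial to avoid A(1,2) strain with the C2 methyl, and the bromide attacks C2 axially from the opposite face, so the arylmethyl group ends up trans to the C3 methyl and the two methyls cis, as in 15. The step needs 1,4- over 1,2-addition (Cu catalysis, ether, low temperature), C- over O-alkylation (soft benzylic bromide) and alkylation at C2 only, which holds because the enolate is generated regiospecifically and consumed before it can equilibrate to C6. The high SN2 reactivity of the electron-rich benzylic bromide offsets the hindrance of forming a quaternary centre next to a tertiary one.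

Step 4
Reactants: 8 (2R,3S)-2,3-dimethyl-2-[(2,3,5,6-tetramethoxyphenyl)methyl]cyclohexan-1-one; 9 5-bromo-2-methylpent-2-ene
Product: 11 (2R,3S)-2,3-dimethyl-1-(4-methylpent-3-en-1-yl)-2-[(2,3,5,6-tetramethoxyphenyl)methyl]cyclohexan-1-ol (both C1 epimers), via (4-methylpent-3-en-1-yl)magnesium bromide 10 (not isolated)
Conditions: 9, Mg, THF, rt; anhydrous CeCl3, THF, −78 °C; 8, −78 → 0 °C; H2O
Reagents that add atoms: none
Why: Organocerium 1,2-addition, the standard answer to hindered, enolisable ketones. The carbinol configuration does not matter because C10 becomes sp2 in step 5; C8 and C9 are untouched.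

Step 5
Reactants: 11 (2R,3S)-2,3-dimethyl-1-(4-methylpent-3-en-1-yl)-2-[(2,3,5,6-tetramethoxyphenyl)methyl]cyclohexan-1-ol
Product: 13 3-{[(1R,2S)-1,2,5,5-tetramethyl-1,2,3,4,5,6,7,8-octahydronaphthalen-1-yl]methyl}-1,2,4,5-tetramethoxybenzene, via ring-B diene 12 (not isolated)
Conditions: MeSO3H (3 equiv), CH2Cl2 (0.02 M), −20 → 0 °C
Reagents that add atoms: none
Why: Dehydrative cation–olefin annulation, the acid closure of 1-(4-methylpent-3-enyl)cyclohexenes to 1,1-dimethyl-octahydronaphthalenes: either epimer of 11 ionises and loses H5 to give 12, Markovnikov protonation of the chain alkene gives the C4 cation, C5 of the ring alkene attacks it (6-endo, the only mode leaving a tertiary cation, at C10), and loss of H5 gives the tetrasubstituted C5=C10 alkene. C9 is quaternary, so C5 is the only ring position from which the C10 cation can lose a proton, and the exocyclic isomer cannot cyclise and returns through the same cation. The arene's one free position is para to C11 and cannot trap either cation.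

Step 6
Reactants: 13 3-{[(1R,2S)-1,2,5,5-tetramethyl-1,2,3,4,5,6,7,8-octahydronaphthalen-1-yl]methyl}-1,2,4,5-tetramethoxybenzene
Product: 14 2,5-dimethoxy-3-{[(1R,2S)-1,2,5,5-tetramethyl-1,2,3,4,5,6,7,8-octahydronaphthalen-1-yl]methyl}cyclohexa-2,5-diene-1,4-dione
Conditions: (NH4)2Ce(NO3)6 (2.5 equiv), MeCN/H2O, 0 °C
Reagents that add atoms: water, O
Why: Oxidative demethylation of a para-dimethoxyarene by Ce(IV) (arene radical cation, ipso attack of water, loss of methanol); both para pairs of methoxy groups give the same quinone. The tetramethoxyarene is oxidised at a much lower potential than the hindered tetrasubstituted alkene.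

Step 7
Reactants: 14 2,5-dimethoxy-3-{[(1R,2S)-1,2,5,5-tetramethyl-1,2,3,4,5,6,7,8-octahydronaphthalen-1-yl]methyl}cyclohexa-2,5-diene-1,4-dione
Product: 15 2-hydroxy-5-methoxy-3-{[(1R,2S)-1,2,5,5-tetramethyl-1,2,3,4,5,6,7,8-octahydronaphthalen-1-yl]methyl}cyclohexa-2,5-diene-1,4-dione
Conditions: KOH, MeOH/H2O, rt; 1 M HCl
Reagents that add atoms: potassium hydroxide, [K+].[OH-]
Why: Addition–elimination of hydroxide on a vinylogous ester. The methoxy group squeezed between a carbonyl and the neopentyl C11 cannot lie in the ring plane and donates less, so its carbon is the more electrophilic; the resulting vinylogous carboxylate resists a second attack. This is the regiochemistry relied on for 2-hydroxy-5-methoxy-3-alkylquinones.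

## Compound list

1 | 1,2,4,5-tetramethoxybenzene | COc1cc(OC)c(OC)cc1OC | starting material
2 | 2,3,5,6-tetramethoxyphenyllithium | [Li]c1c(OC)c(OC)cc(OC)c1OC | intermediate
3 | (2,3,5,6-tetramethoxyphenyl)methanol | OCc1c(OC)c(OC)cc(OC)c1OC | intermediate
4 | 3-(bromomethyl)-1,2,4,5-tetramethoxybenzene | BrCc1c(OC)c(OC)cc(OC)c1OC | intermediate
5 | 2-methylcyclohex-2-en-1-one | CC1=CCCCC1=O | starting material
6 | dimethylaluminium (3S)-2,3-dimethylcyclohex-1-en-1-olate | C[C@H]1CCCC(O[Al](C)C)=C1C | intermediate
7 | lithium trimethyl{[(3S)-2,3-dimethylcyclohex-1-en-1-yl]oxy}alanate | [Li+].C[C@H]1CCCC(O[Al-](C)(C)C)=C1C | intermediate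
8 | (2R,3S)-2,3-dimethyl-2-[(2,3,5,6-tetramethoxyphenyl)methyl]cyclohexan-1-one | COc1cc(OC)c(OC)c(C[C@@]2(C)C(=O)CCC[C@@H]2C)c1OC | intermediate
9 | 5-bromo-2-methylpent-2-ene | CC(C)=CCCBr | starting material
10 | (4-methylpent-3-en-1-yl)magnesium bromide | CC(C)=CCC[Mg]Br | intermediate
11 | (2R,3S)-2,3-dimethyl-1-(4-methylpent-3-en-1-yl)-2-[(2,3,5,6-tetramethoxyphenyl)methyl]cyclohexan-1-ol (C1 epimers) | COc1cc(OC)c(OC)c(C[C@@]2(C)C(O)(CCC=C(C)C)CCC[C@@H]2C)c1OC | intermediate
12 | 3-{[(1R,6S)-1,6-dimethyl-2-(4-methylpent-3-en-1-yl)cyclohex-2-en-1-yl]methyl}-1,2,4,5-tetramethoxybenzene | COc1cc(OC)c(OC)c(C[C@@]2(C)C(CCC=C(C)C)=CCC[C@@H]2C)c1OC | intermediate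
13 | 3-{[(1R,2S)-1,2,5,5-tetramethyl-1,2,3,4,5,6,7,8-octahydronaphthalen-1-yl]methyl}-1,2,4,5-tetramethoxybenzene | COc1cc(OC)c(OC)c(C[C@@]2(C)C3=C(CC[C@@H]2C)C(C)(C)CCC3)c1OC | intermediate
14 | 2,5-dimethoxy-3-{[(1R,2S)-1,2,5,5-tetramethyl-1,2,3,4,5,6,7,8-octahydronaphthalen-1-yl]methyl}cyclohexa-2,5-diene-1,4-dione | COC1=CC(=O)C(OC)=C(C[C@@]2(C)C3=C(CC[C@@H]2C)C(C)(C)CCC3)C1=O | intermediate
15 | 2-hydroxy-5-methoxy-3-{[(1R,2S)-1,2,5,5-tetramethyl-1,2,3,4,5,6,7,8-octahydronaphthalen-1-yl]methyl}cyclohexa-2,5-diene-1,4-dione | COC1=CC(=O)C(O)=C(C[C@@]2(C)C3=C(CC[C@@H]2C)C(C)(C)CCC3)C1=O | target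

## Step count and risks

Total steps: 7. Longest linear sequence: 7 (1 → 3 → 4 → 8 → 11 → 13 → 14 → 15); 5 steps from enone 5.

**Step 3 (key step).**
- What may go wrong: weak enantiofacial discrimination in the methyl transfer (methyl is the least selective alkyl group and the α-methyl twists the enone); slow C-alkylation of the hindered alanate, so that protonation or O-alkylation competes; incomplete anti selectivity at C9.
- Fallback: the three-component operation is split. Setting out from 5, the conjugate addition is run alone and enolate 6 is silylated to trimethyl{[(3S)-2,3-dimethylcyclohex-1-en-1-yl]oxy}silane F1, which is isolated and assayed for enantiopurity. MeLi in THF then releases the aluminium-free lithium enolate, which is benzylated with 4 in THF/DMPU. The sequence returns to the route at 8.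

**Step 5.**
- What may go wrong: 1,2-shift of the arylmethyl or methyl group from C9 to the first-formed carbinol cation at C10 before the ring closes; proton loss from C1 after closure, giving the Δ1(10) isomer; reprotonation of the product with further hydride and methyl shifts.
- Fallback: the carbinol cation is avoided. Setting out from 8, deprotonation at C5 (the only possible site) and triflation with KHMDS/PhNTf2 give the enol triflate (5S,6R)-5,6-dimethyl-6-[(2,3,5,6-tetramethoxyphenyl)methyl]cyclohex-1-en-1-yl trifluoromethanesulfonate F2. Iron-catalysed cross-coupling of F2 with Grignard reagent 10 gives diene 12 as an isolated compound. It is closed at −78 °C with SnCl4 or MeSO3H, so that the only cation next to C9 is the one born by ring closure. The sequence returns at 13.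

**Step 4.**
- What may go wrong: enolisation at C5 or β-hydride reduction instead of addition, because the carbonyl is flanked by a quaternary carbon carrying a bulky arylmethyl group.
- Fallback: a smaller nucleophile is added and the chain completed afterwards. Setting out from 8, vinylmagnesium bromide/CeCl3 gives the vinyl carbinol (2R,3S)-1-ethenyl-2,3-dimethyl-2-[(2,3,5,6-tetramethoxyphenyl)methyl]cyclohexan-1-ol F3. Hydroboration with 9-BBN gives the B-alkyl-9-borabicyclo[3.3.1]nonane adduct F4 (not isolated). Suzuki coupling of F4 with 1-bromo-2-methylprop-1-ene (Pd(dppf)Cl2, aqueous base) returns to the route at 11.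

**Step 7.**
- What may go wrong: attack of hydroxide at the unhindered methoxy-bearing carbon next to the ring CH, or at both positions, giving the regioisomeric hydroxyquinone or over-hydrolysis.
- Fallback: setting out from 14, exhaustive hydrolysis (aqueous NaOH, warm, then acid) gives the dihydroxyquinone 2,5-dihydroxy-3-{[(1R,2S)-1,2,5,5-tetramethyl-1,2,3,4,5,6,7,8-octahydronaphthalen-1-yl]methyl}cyclohexa-2,5-diene-1,4-dione F5. Acid-catalysed mono-methylation in methanol (a vinylogous Fischer esterification) then takes place at the hydroxyl-bearing carbon next to the ring CH, the less hindered of the two. The sequence returns at 15.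

## Further compounds

F1 | step 3 | trimethyl{[(3S)-2,3-dimethylcyclohex-1-en-1-yl]oxy}silane | C[C@H]1CCCC(O[Si](C)(C)C)=C1C
F2 | step 5 | (5S,6R)-5,6-dimethyl-6-[(2,3,5,6-tetramethoxyphenyl)methyl]cyclohex-1-en-1-yl trifluoromethanesulfonate | COc1cc(OC)c(OC)c(C[C@@]2(C)C(OS(=O)(=O)C(F)(F)F)=CCC[C@@H]2C)c1OC
F3 | step 4 | (2R,3S)-1-ethenyl-2,3-dimethyl-2-[(2,3,5,6-tetramethoxyphenyl)methyl]cyclohexan-1-ol (C1 epimers) | COc1cc(OC)c(OC)c(C[C@@]2(C)C(O)(C=C)CCC[C@@H]2C)c1OC
F4 | step 4 | 9-{2-[(2R,3S)-1-hydroxy-2,3-dimethyl-2-[(2,3,5,6-tetramethoxyphenyl)methyl]cyclohexyl]ethyl}-9-borabicyclo[3.3.1]nonane | COc1cc(OC)c(OC)c(C[C@@]2(C)C(O)(CCB3C4CCCC3CCC4)CCC[C@@H]2C)c1OC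
F5 | step 7 | 2,5-dihydroxy-3-{[(1R,2S)-1,2,5,5-tetramethyl-1,2,3,4,5,6,7,8-octahydronaphthalen-1-yl]methyl}cyclohexa-2,5-diene-1,4-dione | OC1=CC(=O)C(O)=C(C[C@@]2(C)C3=C(CC[C@@H]2C)C(C)(C)CCC3)C1=O
A1 | alternative 1 | (+)-sclareolide | C[C@]12CCCC([C@@H]1CC[C@@]3([C@@H]2CC(=O)O3)C)(C)C
A2 | alternative 1 | 8(12)-drimen-11-yl arene (9β-arylmethyl, 10β-methyl, 5α-H): 1,2,4,5-tetramethoxy-3-[(5,5,8a-trimethyl-2-methylidenedecahydronaphthalen-1-yl)methyl]benzene | COc1cc(OC)c(OC)c(C[C@H]2C(=C)CC[C@H]3C(C)(C)CCC[C@]23C)c1OC
A3 | alternative 2 | 6,6-dimethyl-1-vinylcyclohex-1-ene | C=CC1=CCCCC1(C)C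
A4 | alternative 2 | (E)-2-methylbut-2-enal | C/C=C(\C)C=O
A5 | alternative 2 | (1R,2S)-1,2,5,5-tetramethyl-1,2,3,5,6,7,8,8a-octahydronaphthalene-1-carbaldehyde (C8a open) | O=C[C@@]1(C)C2CCCC(C)(C)C2=CC[C@@H]1C
A6 | alternative 3 | [2-(methoxymethyl)pyrrolidin-1-yl](2,5,5-trimethyl-5,6,7,8-tetrahydronaphthalen-1-yl)methanone (one enantiomer; the auxiliary is drawn without its configuration here and in A7) | COCC1CCCN1C(=O)c1c(C)ccc2c1CCCC2(C)C
A7 | alternative 3 | [2-(methoxymethyl)pyrrolidin-1-yl][(1R)-1,2,5,5-tetramethyl-1,4,5,6,7,8-hexahydronaphthalen-1-yl]methanone | COCC1CCCN1C(=O)[C@@]2(C)C3=C(CC=C2C)C(C)(C)CCC3
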